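**Plan**
1. The retrosynthesis first cuts the aryl ester C–O bond between O4 of ring A and the carbonyl of ring B. It then cuts the C3–C4 and C5–C6 bonds of ring A.
2. Enabling feature: in ring A the C1 carboxyl stands between C2–O and C6–propyl. This is the same contiguous array as C5 (ester), C4 (oxygen) and C6 (alkyl) of a 4-oxy-6-propyl-2-pyrone-5-carboxylate, and the remaining C4–O/C5–H pair is a ketene acetal.
3. Forward, the pyrone ring is closed first (β-keto ester plus malonyl dichloride) and O-benzylated. Ring A then arises from it by [4+2] addition of ketene bis(trimethylsilyl) acetal and loss of CO2 and silanol, which leaves only O4 free.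
4. Ring B is not built: 5-propylresorcinol is formylated, 4-O-benzylated, 2-O-methylated and oxidised to the acid.
5. The two halves are joined by esterification, and one hydrogenolysis removes all three benzyl groups.
6. The target has no stereocentre. Control is regiochemical only, from the 5-ester in the cycloaddition and from the hydrogen-bonded ortho hydroxyl in ring B.

Key step: step 5

Remark: the target is achiral, so its SMILES carries no stereodescriptors; 5-propylbenzene-1,3-diol (divarinol) is taken as a purchasable compound.

**Step 1**
Reactants: 1 methyl 3-oxohexanoate; 2 benzyl alcohol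
Product: 3 benzyl 3-oxohexanoate
Conditions: DMAP (0.2 equiv), toluene, reflux, MeOH distilled off
Reagents that add atoms: none
Why: Transesterification of a β-keto ester, which under DMAP catalysis runs through the enol/acylketene manifold far faster than that of a simple ester, is pulled to the benzyl ester by removal of methanol.

**Step 2**
Reactants: 3 benzyl 3-oxohexanoate; 4 malonyl dichloride
Product: 5 benzyl 4-hydroxy-2-oxo-6-propyl-2H-pyran-5-carboxylate
Conditions: neat, rt, 48 h, slow N2 stream
Reagents that add atoms: none
Why: This is the known 4-hydroxy-2-pyrone synthesis from a β-keto ester and malonyl dichloride, in which one acyl chloride C-acylates the activated methylene and the other O-acylates the ketone enol, so the six-membered lactone closes with the ester at C5 between the hydroxyl-bearing C4 and the propyl-bearing C6.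

**Step 3**
Reactants: 5 benzyl 4-hydroxy-2-oxo-6-propyl-2H-pyran-5-carboxylate; 2 benzyl alcohol
Product: 6 benzyl 4-(benzyloxy)-2-oxo-6-propyl-2H-pyran-5-carboxylate
Conditions: PPh3, DIAD, THF, 0 °C to rt
Reagents that add atoms: none
Why: In the Mitsunobu reaction the acidic, vinylogous carboxylic acid OH of a 4-hydroxy-2-pyrone is alkylated on the 4-oxygen under neutral conditions, which spares the base-sensitive pyrone ring and suppresses the C3-alkylation that benzyl halides and carbonate bases can cause.

**Step 4**
Reactants: 7 trimethylsilyl acetate
Product: 9 1,1-bis(trimethylsilyloxy)ethene, via lithium enolate 8 (not isolated)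
Conditions: LiN(i-Pr)2, THF, −78 °C; then Me3SiCl, −78 °C to rt; distillation
Reagents that add atoms: chlorotrimethylsilane, C[Si](C)(C)Cl
Why: Kinetic enolisation of the silyl ester followed by O-silylation of the lithium enolate is the standard preparation of ketene bis(silyl) acetals, and any C-silylated isomer is a bystander in the next step.

**Step 5**
Reactants: 6 benzyl 4-(benzyloxy)-2-oxo-6-propyl-2H-pyran-5-carboxylate; 9 1,1-bis(trimethylsilyloxy)ethene
Product: 13 benzyl 2-(benzyloxy)-4-hydroxy-6-propylbenzoate, via bridged bicyclic lactone 10 (not isolated), via bis(silyloxy)cyclohexadiene 11 (not isolated), via aryl trimethylsilyl ether 12 (not isolated)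
Conditions: 9 (5 equiv), o-xylene, 140 °C, sealed tube; then 1 M HCl, THF, rt
Reagents that add atoms: none
Why: The reaction is an inverse-electron-demand Diels–Alder addition in which the electron-rich alkene 9 meets the C3=C4–C5=C6 diene of 6; bonding runs ahead between the unsubstituted terminus of 9 and C6, the β-carbon of the 5-ester and δ-carbon of the lactone carbonyl, and is completed between the dioxygenated carbon of 9 and C3, so that the 2-oxabicyclo[2.2.2]octenone 10 results. At the reaction temperature 10 loses CO2 by retro-[4+2] cleavage to give diene 11, 1,2-elimination of Me3SiOH makes the ring aromatic (12), and dilute acid frees the phenol; any 11 that survives is hydrolysed by the same acid to the dienone tautomer of 13, so both channels converge. The closest known reaction type is the conversion of 2-pyrone-5-carboxylates (coumalates) and of 6-alkyl-2-pyrone-3-carboxylates with 1,1-dialkoxyethenes into alkoxybenzoates by cycloaddition, CO2 extrusion and loss of alcohol. Ring A is closed in an intermolecular [4+2] mode, four carbons from the pyrone and two from 9 with formation of C3–C4 and C5–C6 (ring A numbering), and the two bridgehead stereocentres of racemic 10 vanish on aromatisation, so no stereocontrol is required. The selectivity needed is regiochemical, oxygen para to the ester: it is secured by the 5-ester, which places the largest LUMO coefficient on C6, whereas C3 is made electron-rich by the adjacent 4-benzyloxy group and cannot accept the nucleophilic terminus. The 4-benzyloxy group sits on the central, nodal carbon of the C3–C4–C5 allyl-anion-like unit that takes up the charge, so it costs mainly ground-state stabilisation, and this handicap and the crowding by the 6-propyl group are answered with excess 9 and 140 °C.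

**Step 6**
Reactants: 14 5-propylbenzene-1,3-diol (divarinol)
Product: 16 2,4-dihydroxy-6-propylbenzaldehyde, via aryl iminium chloride 15 (not isolated)
Conditions: POCl3, DMF, 0 °C to rt; then H2O, 50 °C
Reagents that add atoms: N,N-dimethylformamide, CN(C)C=O; water, O
Why: Vilsmeier–Haack formylation of a 5-alkylresorcinol takes place para to one hydroxyl and ortho to the other, as with orcinol and olivetol, rather than at the crowded carbon between the two hydroxyls.

**Step 7**
Reactants: 16 2,4-dihydroxy-6-propylbenzaldehyde
Product: 17 4-(benzyloxy)-2-hydroxy-6-propylbenzaldehyde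
Conditions: BnBr (1.05 equiv), K2CO3 (1.1 equiv), acetone, reflux
Reagents that add atoms: benzyl bromide, BrCc1ccccc1
Why: Williamson ether synthesis with about one equivalent of halide is selective for the 4-hydroxyl because the 2-hydroxyl is tied up in a hydrogen bond to the aldehyde oxygen and its phenoxide is the weaker nucleophile.

**Step 8**
Reactants: 17 4-(benzyloxy)-2-hydroxy-6-propylbenzaldehyde
Product: 18 4-(benzyloxy)-2-methoxy-6-propylbenzaldehyde
Conditions: MeI (excess), K2CO3, DMF, rt
Reagents that add atoms: iodomethane, CI
Why: Williamson methylation with excess iodomethane in a dipolar aprotic solvent overcomes the hydrogen bond and caps the only remaining hydroxyl.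

**Step 9**
Reactants: 18 4-(benzyloxy)-2-methoxy-6-propylbenzaldehyde
Product: 19 4-(benzyloxy)-2-methoxy-6-propylbenzoic acid
Conditions: NaClO2, NaH2PO4, 2-methyl-2-butene, t-BuOH/H2O, rt
Reagents that add atoms: sodium chlorite, [Na+].[O-]Cl=O
Why: The Pinnick oxidation turns hindered, electron-rich aromatic aldehydes into acids without touching benzyl or methyl ethers, and 2-methyl-2-butene traps the hypochlorous acid that would otherwise chlorinate the ring.

**Step 10**
Reactants: 19 4-(benzyloxy)-2-methoxy-6-propylbenzoic acid; 13 benzyl 2-(benzyloxy)-4-hydroxy-6-propylbenzoate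
Product: 21 benzyl 2-(benzyloxy)-4-{[4-(benzyloxy)-2-methoxy-6-propylbenzoyl]oxy}-6-propylbenzoate, via mixed trifluoroacetic anhydride 20 (not isolated)
Conditions: (CF3CO)2O, toluene, rt
Reagents that add atoms: none
Why: Esterification through the mixed trifluoroacetic anhydride is the classical depside coupling, since the doubly ortho-substituted, electron-rich aroyl group ionises easily towards an acylium ion that escapes the steric block and is taken up by the single free hydroxyl of 13.

**Step 11**
Reactants: 21 benzyl 2-(benzyloxy)-4-{[4-(benzyloxy)-2-methoxy-6-propylbenzoyl]oxy}-6-propylbenzoate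
Product: 22 2-hydroxy-4-[(4-hydroxy-2-methoxy-6-propylbenzoyl)oxy]-6-propylbenzoic acid (CNP0147807.0)
Conditions: H2 (1 atm), 10% Pd/C, EtOAc, rt
Reagents that add atoms: none
Why: Catalytic hydrogenolysis removes the benzyl ester and both aryl benzyl ethers in one neutral operation at room temperature, conditions under which the aryl ester link, the methyl ether and the decarboxylation-prone salicylic acid should persist.

**Compound list**
1 | methyl 3-oxohexanoate | CCCC(=O)CC(=O)OC | starting material
2 | benzyl alcohol | OCc1ccccc1 | starting material
3 | benzyl 3-oxohexanoate | CCCC(=O)CC(=O)OCc1ccccc1 | intermediate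
4 | malonyl dichloride | O=C(Cl)CC(=O)Cl | starting material
5 | benzyl 4-hydroxy-2-oxo-6-propyl-2H-pyran-5-carboxylate | CCCC1=C(C(=O)OCc2ccccc2)C(O)=CC(=O)O1 | intermediate
6 | benzyl 4-(benzyloxy)-2-oxo-6-propyl-2H-pyran-5-carboxylate | CCCC1=C(C(=O)OCc2ccccc2)C(OCc2ccccc2)=CC(=O)O1 | intermediate
7 | trimethylsilyl acetate | CC(=O)O[Si](C)(C)C | starting material
8 | lithium 1-(trimethylsilyloxy)ethen-1-olate (not isolated) | [Li+].C=C([O-])O[Si](C)(C)C | intermediate
9 | 1,1-bis(trimethylsilyloxy)ethene | C=C(O[Si](C)(C)C)O[Si](C)(C)C | intermediate
10 | benzyl 5-(benzyloxy)-3-oxo-1-propyl-8,8-bis(trimethylsilyloxy)-2-oxabicyclo[2.2.2]oct-5-ene-6-carboxylate (racemic, not isolated) | CCCC12CC(O[Si](C)(C)C)(O[Si](C)(C)C)C(C(=O)O1)C(OCc1ccccc1)=C2C(=O)OCc1ccccc1 | intermediate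
11 | benzyl 6-(benzyloxy)-2-propyl-4,4-bis(trimethylsilyloxy)cyclohexa-1,5-diene-1-carboxylate (not isolated) | CCCC1=C(C(=O)OCc2ccccc2)C(OCc2ccccc2)=CC(O[Si](C)(C)C)(O[Si](C)(C)C)C1 | intermediate
12 | benzyl 2-(benzyloxy)-6-propyl-4-(trimethylsilyloxy)benzoate (not isolated) | CCCc1cc(O[Si](C)(C)C)cc(OCc2ccccc2)c1C(=O)OCc1ccccc1 | intermediate
13 | benzyl 2-(benzyloxy)-4-hydroxy-6-propylbenzoate | CCCc1cc(O)cc(OCc2ccccc2)c1C(=O)OCc1ccccc1 | intermediate
14 | 5-propylbenzene-1,3-diol (divarinol) | CCCc1cc(O)cc(O)c1 | starting material
15 | N-(2,4-dihydroxy-6-propylbenzylidene)-N-methylmethanaminium chloride (not isolated) | CCCc1cc(O)cc(O)c1C=[N+](C)C.[Cl-] | intermediate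
16 | 2,4-dihydroxy-6-propylbenzaldehyde | CCCc1cc(O)cc(O)c1C=O | intermediate
17 | 4-(benzyloxy)-2-hydroxy-6-propylbenzaldehyde | CCCc1cc(OCc2ccccc2)cc(O)c1C=O | intermediate
18 | 4-(benzyloxy)-2-methoxy-6-propylbenzaldehyde | CCCc1cc(OCc2ccccc2)cc(OC)c1C=O | intermediate
19 | 4-(benzyloxy)-2-methoxy-6-propylbenzoic acid | CCCc1cc(OCc2ccccc2)cc(OC)c1C(=O)O | intermediate
20 | 4-(benzyloxy)-2-methoxy-6-propylbenzoic trifluoroacetic anhydride (not isolated) | CCCc1cc(OCc2ccccc2)cc(OC)c1C(=O)OC(=O)C(F)(F)F | intermediate
21 | benzyl 2-(benzyloxy)-4-{[4-(benzyloxy)-2-methoxy-6-propylbenzoyl]oxy}-6-propylbenzoate | CCCc1cc(OC(=O)c2c(CCC)cc(OCc3ccccc3)cc2OC)cc(OCc2ccccc2)c1C(=O)OCc1ccccc1 | intermediate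
22 | 2-hydroxy-4-[(4-hydroxy-2-methoxy-6-propylbenzoyl)oxy]-6-propylbenzoic acid | CCCc1cc(OC(=O)c2c(CCC)cc(O)cc2OC)cc(O)c1C(=O)O | target

**Total step count:** 11
**Longest linear sequence:** 6 steps (1, 2, 3, 5, 10, 11; the ring B branch 6, 7, 8, 9, 10, 11 is equally long)

**Steps most likely to fail**

Step 5.
- What may go wrong: the cycloaddition may be too slow, for three reasons. These are the donor at C4, twisting of the doubly flanked 5-ester out of conjugation, and crowding at C6.
- Thermal decay and protodesilylation of 9 could then outrun the addition. Conjugate addition at C6 could also be followed by opening of the lactone instead of closure at C3.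
- Fallback: ring A is taken from a preformed arene instead of being built, setting out from 14.
- Carboxylation of 14 with MeOMgOCO2Me in DMF at 120 °C (Kolbe–Schmitt type, established for 5-alkylresorcinols) should give 2,4-dihydroxy-6-propylbenzoic acid F1.
- Alkylation of the carboxylate of F1 (BnBr, KHCO3, DMF, rt) should give benzyl 2,4-dihydroxy-6-propylbenzoate F2.
- Coupling of F2 with 19 through 20 under the conditions of step 10 should acylate only the 4-hydroxyl, because the 2-hydroxyl is hydrogen-bonded to the ester. The product is benzyl 4-{[4-(benzyloxy)-2-methoxy-6-propylbenzoyl]oxy}-2-hydroxy-6-propylbenzoate F3.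
- Hydrogenolysis of F3 as in step 11 comes back to the route at 22.

Step 2.
- What may go wrong: the acid chloride may self-condense, the first-formed hydroxypyrone may be over-acylated, and the benzyl ester may be cleaved by the acid that is released.
- Fallback: the two acylations are separated, setting out from 3.
- C-acylation of 3 with methyl 3-chloro-3-oxopropanoate (MgCl2, pyridine, CH2Cl2, 0 °C) should give 1-benzyl 5-methyl 2-butanoyl-3-oxopentanedioate F4.
- DBU in refluxing toluene then lets the enol oxygen of the butanoyl ketone attack the methyl ester, which is the known lactonisation of 3,5-dioxo esters. This comes back to the route at 5.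

Step 10.
- What may go wrong: acyl transfer to the weakly nucleophilic phenol may be slow, so that trifluoroacetylation of 13, ring C-acylation or acid-induced loss of the electron-rich benzyl ether competes.
- Fallback: acid-mediated activation in the flask is replaced by a preformed acyl halide used under basic conditions, setting out from 19.
- Oxalyl chloride with catalytic DMF in CH2Cl2 should give 4-(benzyloxy)-2-methoxy-6-propylbenzoyl chloride F5, freed of volatiles.
- F5 is then combined with 13, Et3N and DMAP in CH2Cl2 (nucleophilic catalysis through the acylpyridinium ion), which comes back to the route at 21.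

**Further compounds**
F1 | step 5 | 2,4-dihydroxy-6-propylbenzoic acid | CCCc1cc(O)cc(O)c1C(=O)O
F2 | step 5 | benzyl 2,4-dihydroxy-6-propylbenzoate | CCCc1cc(O)cc(O)c1C(=O)OCc1ccccc1
F3 | step 5 | benzyl 4-{[4-(benzyloxy)-2-methoxy-6-propylbenzoyl]oxy}-2-hydroxy-6-propylbenzoate | CCCc1cc(OC(=O)c2c(CCC)cc(OCc3ccccc3)cc2OC)cc(O)c1C(=O)OCc1ccccc1
F4 | step 2 | 1-benzyl 5-methyl 2-butanoyl-3-oxopentanedioate | CCCC(=O)C(C(=O)OCc1ccccc1)C(=O)CC(=O)OC
F5 | step 10 | 4-(benzyloxy)-2-methoxy-6-propylbenzoyl chloride | CCCc1cc(OCc2ccccc2)cc(OC)c1C(=O)Cl
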